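The readings were generated by integration with made-up constants; scatter was added.

Start at early times, with the first readings of the two earlier runs.

| flask | substrate | partner | remark | time |
|---|---|---|---|---|
| west | 0.028 M | 1.1 equiv | run made earlier |  |
| south | 0.044 M | 1.1 equiv | run made earlier |  |
| flask | 0.020 M | 1.10 equiv |  | 20 min |

| run | time / min | substrate / % | mono adduct / % |
|---|---|---|---|
| west | 1.50 | 68 | 17 |
| west | 2.50 | 70 | 16 |
| west | 4.00 | 73 | 14 |
| west | 6.00 | 73 | 17 |
| west | 8.00 | 73 | 13 |
| west | 12.0 | 67 | 11 |
| west | 20.0 | 74 | 7 |
| south | 1.50 | 63 | 18 |
| south | 2.50 | 64 | 17 |
| south | 4.00 | 66 | 11 |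
| south | 6.00 | 66 | 12 |
| south | 8.00 | 61 | 7 |
| south | 12.0 | 65 | 4 |
| south | 20.0 | 64 | 1 |

(readings scatter by 1.5 percentage points)



- the substrate standing at 20 min, as a percentage of the substrate charged
- the mono adduct standing at 20 min, as a percentage of the substrate charged
- the bis adduct standing at 20 min, as a percentage of the substrate charged

Draw the substrate curve first. West has lost 32.0% by its first reading at 1.50 min, so the opening slope is steep. A knee follows, then a level: substrate reads 73% at 4.00 min and 74% at 20.0 min. Average the seven readings of each run. The means read 71.1% in west and 64.1% in south. Between west and south the substrate lost grows about as the root of c(substrate), so I set this flask's level at 75.6%.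

Now subtract. Take mono at the knee as the mean of the first two readings, 16.5% in west and 17.5% in south. Substrate lost minus that mono, counting no other product, is my estimate of the knee bis: 12.4% in west, 18.4% in south. Per c(substrate) the two runs nearly agree, so scale in proportion: this flask's knee bis is 8.59%.

West's adducts then hold about 0.413 equiv of partner against 1.1 equiv charged, yet substrate stops. Read partner as the limiting reagent, lost by another path near the knee. Bis carries a second partner, so expect it flat past the knee while mono sinks.

The forecast gives substrate 76.5%, mono 10% and bis 13.5%, on the ground that “Mono keeps draining into bis without returning substrate.” On bis it stands above my knee bis.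

The flask gives substrate 75.6%, mono 9.40% and bis 7.33%. Partner is down to 0.0654% of its charge at 2.00 min, and bis already stands at 7.32% then and 7.33% at 20.0 min, while side product climbs to 7.71%. The knee bis lay 1.3 percentage points above the result.

    substrate + partner → mono adduct + by-product (k = 0.770 /M/s)
    mono adduct + by-product → side product (k = 0.0930 /M/s)
    partner → decomposed reagent (k = 0.0430 /s)
    partner + mono adduct → bis adduct + by-product (k = 2.00 /M/s)

Read the same flask at 50 min: knee bis says bis stays at its knee value, 8.59% by my reckoning. Computed, bis is 7.33% and mono 4.61%.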